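The readings stem from a simulated flask with constants of no real substance; noise was put on by code.

Start from what the ring costs.

| setting | green | ochre | violet | flask |
|---|---|---|---|---|
| starting material | 9.5 mM | 38 mM | 19 mM | 19 mM |
| protic impurity | 1.9 mM | 1.9 mM | 3.8 mM | 1.90 mM |
| remark | run made earlier | run made earlier | run made earlier |  |
| time |  |  |  | 40 min |

| run | time / min | starting material / % | ring / % | side product / % |
|---|---|---|---|---|
| green | 6.00 | 0.8 | 76.8 | 4.0 |
| green | 12.0 | 0 | 78.2 | 3.5 |
| green | 15.0 | 0 | 77.6 | 3.1 |
| green | 25.0 | 0.2 | 78.7 | 3.8 |
| green | 30.0 | 0 | 78.0 | 3.2 |
| green | 40.0 | 0 | 77.5 | 3.9 |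
| ochre | 2.00 | 0 | 81.9 | 13.9 |
| ochre | 6.00 | 0.9 | 81.5 | 13.4 |
| ochre | 12.0 | 0 | 81.6 | 13.7 |
| ochre | 15.0 | 0 | 81.6 | 14.6 |
| ochre | 25.0 | 0.6 | 81.6 | 14.3 |
| ochre | 30.0 | 0 | 82.0 | 13.6 |
| ochre | 40.0 | 0 | 81.7 | 13.7 |
| violet | 8.00 | 0.6 | 74.2 | 5.9 |
| violet | 15.0 | 0 | 73.5 | 5.2 |
| violet | 25.0 | 0.2 | 74.8 | 5.3 |
| violet | 30.0 | 0.7 | 74.6 | 6.7 |
| violet | 40.0 | 0 | 73.9 | 5.2 |

(standard deviation of a reading: 0.5 percentage points)

* the state of affairs at 40 min: stopped, and by what, or still going (it is still moving / all of the starting material has reacted / forward and back rates have come level)
* part of the starting material gone at 40 min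
* the ring standing at 40 min, as a percentage of the starting material charged
* the side product standing at 40 min, as a percentage of the starting material charged

Take the protic impurity first. In the ochre run, ring and side product leave 4.60% of the charge missing at 40.0 min, where impurity over starting material is 5.00%, and in the violet run the gap is 20.9% against 20.0%. So you count one starting material lost per impurity, and the flask keeps a share of 90.0% for ring and side product. The green run, with a smaller charge of starting material than the flask, reads 0% of it at 12.0 min, the ochre run, with a larger charge, reads 0% at 12.0 min, and the ring in both stays level from there to 40.0 min within the scatter of 0.5 percentage points, so you expect the flask, whose impurity equals theirs and whose charge lies between, to have stopped by 40 min, with its starting material used up.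

What remains is the split. Ring forms at a rate constant times [starting material], side product at another constant times [starting material][ring], and when you divide the two rates [starting material] cancels, however fast it falls. Freeze that ratio of constants, the selectivity factor S, and while little ring is lost, side product, counted double, over ring comes to S[ring]. The ochre run, whose side product reading of 13.7% is higher than in the other runs, gives the reading S = 5.40 M⁻¹. For the flask, S times the charge is 0.103, and ring plus that number times ring squared must equal the share, which gives you ring 82.9% and side product 7.06%.

The forecast says all of the starting material has reacted, with conversion 100%, ring 83% and side product 7.1%, on the ground that “The side-product share of the non-quenched material rises with effective concentration”.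

The flask gives ring 82.7% and side product 7.26% at conversion 100%: all of the starting material has reacted.

    starting material → ring (k = 0.115 s⁻¹)
    2 starting material ⇌ open dimer (K = 49.6 M⁻¹, k = 17.2 M⁻¹ s⁻¹)
    starting material + ring ⇌ idle adduct, settled at all times (K = 80.0 M⁻¹)
    starting material + protic impurity → quenched substrate (k = 46.4 M⁻¹ s⁻¹)
    starting material + ring → side product (k = 0.731 M⁻¹ s⁻¹)

With the step from starting material + ring to side product struck out, the flask's ring stands at 90.0%, beside the share of 90.0%. S applied to the flask's ring of 82.7% gives side product 7.03%, against 7.26% standing. The neighbour flask with 3.2 mM of protic impurity has a share of 83.2%, so S gives it ring 77.1% and side product 6.09%, and it stands at ring 76.9% and side product 6.29%.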